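The retrosynthesis first removes the indole N–Si bond, then takes the pyrrole back to an N-tosyl-2,5-dihydropyrrole and cuts pyrrole C3=C4 by metathesis. It then cuts the sulfonamide N–C(sp3) bond, the oxazole C2–C(sp3) bond, oxazole C4–I, oxazole C4–C5 and O1–C2, and indole C3–CHO.
Enabling feature: the pyrrole ring has one substituent only, the bond from its C2 to oxazole C2, and C3, C4 and C5 are plain CH positions. C3=C4 can therefore be made from two terminal CH=CH2 groups, one on the carbon attached to oxazole C2 and one in an N-allyl group.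
Forward order: the indole (rings A and B) is bought. The oxazole (ring C) is built on its C3 aldehyde, iodinated at C4 and extended at C2. The pyrrole (ring D) is closed last and then aromatised.
Stereochemistry: the target has no stereocentre. The single sp3 centre made on the way is racemic and disappears on aromatisation.

Key step: step 7

Remark: every intermediate with an sp3 stereocentre is carried as a racemate, which suffices for an achiral target, and the four numbered starting materials are taken to be catalogue chemicals.

Step 1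
Reactants: 1 6-bromo-4-methoxy-1H-indole
Product: 3 6-bromo-4-methoxy-1H-indole-3-carbaldehyde, via iminium chloride 2 (not isolated)
Conditions: POCl3 (1.2 equiv), DMF, 0 °C to 40 °C; then 2 M aq NaOH, rt
Reagents that add atoms: N,N-dimethylformamide CN(C)C=O; water O
Why: Vilsmeier–Haack formylation, in which the chloroiminium ion made from DMF and POCl3 attacks the enamine-like C3, the most nucleophilic carbon of an N-unsubstituted indole, and alkaline hydrolysis of iminium salt 2 releases the aldehyde while the aryl bromide and the methyl ether stay inert.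

Step 2
Reactants: 3 6-bromo-4-methoxy-1H-indole-3-carbaldehyde; 4 p-toluenesulfonylmethyl isocyanide (TosMIC)
Product: 6 5-(6-bromo-4-methoxy-1H-indol-3-yl)oxazole, via 4-tosyloxazoline 5 (not isolated)
Conditions: K2CO3 (2 equiv), MeOH, reflux
Reagents that add atoms: none
Why: van Leusen oxazole synthesis, in which deprotonated TosMIC adds to the aldehyde carbon (C4–C5 bond), the alkoxide closes onto the isocyanide carbon (O1–C2 bond) to give oxazoline 5, and loss of p-toluenesulfinate aromatises it to the 5-substituted oxazole, a sequence well known for N-unprotected indole-3-carbaldehydes.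

Step 3
Reactants: 6 5-(6-bromo-4-methoxy-1H-indol-3-yl)oxazole
Product: 8 5-[6-bromo-4-methoxy-1-(triisopropylsilyl)-1H-indol-3-yl]oxazole, via sodium indolide 7 (not isolated)
Conditions: NaH (1.2 equiv), THF, 0 °C; then i-Pr3SiCl, 0 °C to rt
Reagents that add atoms: chlorotriisopropylsilane CC(C)[Si](Cl)(C(C)C)C(C)C
Why: N-silylation of an indolide anion, in which the indole N–H is the only proton that NaH removes and the bulky silyl group both masks that proton for the strongly basic steps ahead and shields indole C2 from metalation and halogenation.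

Step 4
Reactants: 8 5-[6-bromo-4-methoxy-1-(triisopropylsilyl)-1H-indol-3-yl]oxazole
Product: 11 5-[6-bromo-4-methoxy-1-(triisopropylsilyl)-1H-indol-3-yl]-4-iodooxazole, via 2-lithiooxazole 9 (not isolated), via lithium isocyanoenolate 10 (not isolated)
Conditions: LiN(SiMe3)2 (1.2 equiv), THF–DMPU, −78 °C; then I2, −78 °C; aq Na2S2O3
Reagents that add atoms: iodine II
Why: Deprotonative C4 iodination of a 5-substituted oxazole, in which the amide base removes the acidic C2–H, 2-lithiooxazole 9 equilibrates with ring-opened isocyanoenolate 10 (favoured by the polar cosolvent DMPU), the enolate carbon of 10 (the future C4) attacks iodine, and re-closure with proton transfer returns the oxazole with iodine at C4 and C2–H restored, while a lithium amide cannot exchange with the aryl bromide.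

Step 5
Reactants: 11 5-[6-bromo-4-methoxy-1-(triisopropylsilyl)-1H-indol-3-yl]-4-iodooxazole; 12 acrolein
Product: 14 1-{5-[6-bromo-4-methoxy-1-(triisopropylsilyl)-1H-indol-3-yl]-4-iodooxazol-2-yl}prop-2-en-1-ol (racemic), via oxazol-2-ylmagnesium chloride 13 (not isolated)
Conditions: TMPMgCl·LiCl (TMP = 2,2,6,6-tetramethylpiperidin-1-yl, 1.2 equiv), THF, −40 °C; then freshly distilled acrolein, −78 °C to −20 °C; aq NH4Cl
Reagents that add atoms: none
Why: Deprotonative magnesiation followed by 1,2-addition of a heteroaryl Grignard reagent to an enal, in which oxazole C2–H is by far the most acidic C–H of 11, the hindered amide base undergoes no halogen–metal exchange at C–I or C–Br, the covalent C–Mg bond keeps the oxazole ring closed, and the hard nucleophile attacks the carbonyl carbon of acrolein to set the carbinol centre without control (racemic).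

Step 6
Reactants: 14 1-{5-[6-bromo-4-methoxy-1-(triisopropylsilyl)-1H-indol-3-yl]-4-iodooxazol-2-yl}prop-2-en-1-ol (racemic); 15 N-allyl-4-methylbenzenesulfonamide
Product: 16 N-allyl-N-(1-{5-[6-bromo-4-methoxy-1-(triisopropylsilyl)-1H-indol-3-yl]-4-iodooxazol-2-yl}allyl)-4-methylbenzenesulfonamide (racemic)
Conditions: PPh3 (1.5 equiv), DIAD (1.5 equiv), THF, 0 °C to rt
Reagents that add atoms: none
Why: Mitsunobu N-alkylation of a sulfonamide, in which PPh3 and DIAD turn the secondary allylic hydroxyl into an alkoxyphosphonium leaving group that the deprotonated sulfonamide displaces at the carbinol carbon, direct substitution being favoured because the electron-poor oxazol-2-yl group disfavours an allyl cation and speeds SN2 attack much as a carbonyl group would, and inversion has no consequence at a racemic centre.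

Step 7
Reactants: 16 N-allyl-N-(1-{5-[6-bromo-4-methoxy-1-(triisopropylsilyl)-1H-indol-3-yl]-4-iodooxazol-2-yl}allyl)-4-methylbenzenesulfonamide (racemic)
Product: 17 5-[6-bromo-4-methoxy-1-(triisopropylsilyl)-1H-indol-3-yl]-4-iodo-2-(1-tosyl-2,5-dihydro-1H-pyrrol-2-yl)oxazole (racemic)
Conditions: (H2IMes)(PCy3)Cl2Ru=CHPh (second-generation Grubbs catalyst, 5 mol %), CH2Cl2 (0.01 M), 40 °C
Reagents that add atoms: none
Why: After loss of PCy3 the ruthenium alkylidene exchanges first with the unhindered N-allyl terminus of 16, which places a Ru=CH unit three atoms away from the branched vinyl group. Intramolecular [2+2] cycloaddition onto that vinyl group gives a ruthenacyclobutane, and its cycloreversion forms the C3=C4 double bond of the dihydropyrrole and a Ru=CH2 carrier, so that each turnover expels ethylene, whose escape from warm CH2Cl2 drives the reaction. The closest known reaction type is ring-closing metathesis of N-sulfonyl diallylamines to N-sulfonyl-3-pyrrolines, and the one ring formed is five-membered, closes by alkene–alkene metathesis of a 1,6-diene and can only hold a cis alkene. No stereocentre is created, and the racemic carbon between oxazole C2 and nitrogen is not touched. The step needs chemoselectivity only, and the substrate secures it because its two terminal alkenes are the only alkenes present, the sulfonamide nitrogen and the weakly basic oxazole nitrogen next to iodine bind ruthenium poorly, and C(sp2)–I and C(sp2)–Br bonds are inert to ruthenium alkylidenes, while high dilution suppresses intermolecular metathesis.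

Step 8
Reactants: 17 5-[6-bromo-4-methoxy-1-(triisopropylsilyl)-1H-indol-3-yl]-4-iodo-2-(1-tosyl-2,5-dihydro-1H-pyrrol-2-yl)oxazole (racemic)
Product: 19 5-[6-bromo-4-methoxy-1-(triisopropylsilyl)-1H-indol-3-yl]-4-iodo-2-(1H-pyrrol-2-yl)oxazole, via 2H-pyrrole 18 (not isolated)
Conditions: KOt-Bu (2.5 equiv), THF, 0 °C to rt; aq NH4Cl
Reagents that add atoms: none
Why: Base-induced elimination of sulfinate (E1cB type) from an N-sulfonyl-3-pyrroline, in which the ring C2–H, acidified by the oxazole, the ring alkene and the sulfonamide nitrogen, is removed, p-toluenesulfinate leaves from nitrogen to give 2H-pyrrole 18, and a prototropic shift from the CH2 carbon to nitrogen gives the only 1H-pyrrole the skeleton allows, while brief exposure in THF at or below room temperature should spare C–I and C–Br and any partial loss of the silyl group is harmless because it is removed next.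

Step 9
Reactants: 19 5-[6-bromo-4-methoxy-1-(triisopropylsilyl)-1H-indol-3-yl]-4-iodo-2-(1H-pyrrol-2-yl)oxazole
Product: 20 5-(6-bromo-4-methoxy-1H-indol-3-yl)-4-iodo-2-(1H-pyrrol-2-yl)oxazole (target CNP0134885.0)
Conditions: Bu4NF (1.1 equiv), THF, 0 °C, light excluded
Reagents that add atoms: none
Why: Fluoride-induced N–Si cleavage, in which the strong Si–F bond and the good leaving-group ability of the indolide make removal of the N-triisopropylsilyl group fast at 0 °C, conditions that leave the C–I and C–Br bonds, the methyl ether and the pyrrole N–H untouched.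

Compound list
1 | 6-bromo-4-methoxy-1H-indole | COc1cc(Br)cc2[nH]ccc12 | starting material
2 | [(6-bromo-4-methoxy-1H-indol-3-yl)methylidene]dimethylammonium chloride | COc1cc(Br)cc2[nH]cc(C=[N+](C)C)c12.[Cl-] | intermediate
3 | 6-bromo-4-methoxy-1H-indole-3-carbaldehyde | COc1cc(Br)cc2[nH]cc(C=O)c12 | intermediate
4 | p-toluenesulfonylmethyl isocyanide (TosMIC) | Cc1ccc(S(=O)(=O)C[N+]#[C-])cc1 | starting material
5 | 5-(6-bromo-4-methoxy-1H-indol-3-yl)-4-tosyl-4,5-dihydrooxazole (racemic, relative configuration without consequence because both centres are lost) | COc1cc(Br)cc2[nH]cc(C3OC=NC3S(=O)(=O)c3ccc(C)cc3)c12 | intermediate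
6 | 5-(6-bromo-4-methoxy-1H-indol-3-yl)oxazole | COc1cc(Br)cc2[nH]cc(-c3cnco3)c12 | intermediate
7 | sodium 6-bromo-4-methoxy-3-(oxazol-5-yl)indol-1-ide | COc1cc(Br)cc2[n-]cc(-c3cnco3)c12.[Na+] | intermediate
8 | 5-[6-bromo-4-methoxy-1-(triisopropylsilyl)-1H-indol-3-yl]oxazole | COc1cc(Br)cc2n([Si](C(C)C)(C(C)C)C(C)C)cc(-c3cnco3)c12 | intermediate
9 | {5-[6-bromo-4-methoxy-1-(triisopropylsilyl)-1H-indol-3-yl]oxazol-2-yl}lithium | COc1cc(Br)cc2n([Si](C(C)C)(C(C)C)C(C)C)cc(-c3cnc([Li])o3)c12 | intermediate
10 | lithium (Z)-1-[6-bromo-4-methoxy-1-(triisopropylsilyl)-1H-indol-3-yl]-2-isocyanoethen-1-olate | COc1cc(Br)cc2n([Si](C(C)C)(C(C)C)C(C)C)cc(/C(O[Li])=C/[N+]#[C-])c12 | intermediate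
11 | 5-[6-bromo-4-methoxy-1-(triisopropylsilyl)-1H-indol-3-yl]-4-iodooxazole | COc1cc(Br)cc2n([Si](C(C)C)(C(C)C)C(C)C)cc(-c3ocnc3I)c12 | intermediate
12 | acrolein | C=CC=O | starting material
13 | {5-[6-bromo-4-methoxy-1-(triisopropylsilyl)-1H-indol-3-yl]-4-iodooxazol-2-yl}magnesium chloride (as its LiCl complex) | COc1cc(Br)cc2n([Si](C(C)C)(C(C)C)C(C)C)cc(-c3oc([Mg]Cl)nc3I)c12 | intermediate
14 | 1-{5-[6-bromo-4-methoxy-1-(triisopropylsilyl)-1H-indol-3-yl]-4-iodooxazol-2-yl}prop-2-en-1-ol (racemic) | COc1cc(Br)cc2n([Si](C(C)C)(C(C)C)C(C)C)cc(-c3oc(C(O)C=C)nc3I)c12 | intermediate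
15 | N-allyl-4-methylbenzenesulfonamide | C=CCNS(=O)(=O)c1ccc(C)cc1 | starting material
16 | N-allyl-N-(1-{5-[6-bromo-4-methoxy-1-(triisopropylsilyl)-1H-indol-3-yl]-4-iodooxazol-2-yl}allyl)-4-methylbenzenesulfonamide (racemic) | COc1cc(Br)cc2n([Si](C(C)C)(C(C)C)C(C)C)cc(-c3oc(C(C=C)N(CC=C)S(=O)(=O)c4ccc(C)cc4)nc3I)c12 | intermediate
17 | 5-[6-bromo-4-methoxy-1-(triisopropylsilyl)-1H-indol-3-yl]-4-iodo-2-(1-tosyl-2,5-dihydro-1H-pyrrol-2-yl)oxazole (racemic) | COc1cc(Br)cc2n([Si](C(C)C)(C(C)C)C(C)C)cc(-c3oc(C4C=CCN4S(=O)(=O)c4ccc(C)cc4)nc3I)c12 | intermediate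
18 | 5-[6-bromo-4-methoxy-1-(triisopropylsilyl)-1H-indol-3-yl]-4-iodo-2-(2H-pyrrol-5-yl)oxazole | COc1cc(Br)cc2n([Si](C(C)C)(C(C)C)C(C)C)cc(-c3oc(C4=NCC=C4)nc3I)c12 | intermediate
19 | 5-[6-bromo-4-methoxy-1-(triisopropylsilyl)-1H-indol-3-yl]-4-iodo-2-(1H-pyrrol-2-yl)oxazole | COc1cc(Br)cc2n([Si](C(C)C)(C(C)C)C(C)C)cc(-c3oc(-c4ccc[nH]4)nc3I)c12 | intermediate
20 | 5-(6-bromo-4-methoxy-1H-indol-3-yl)-4-iodo-2-(1H-pyrrol-2-yl)oxazole (CNP0134885.0, no stereocentre) | COc1cc(Br)cc2[nH]cc(-c3oc(-c4ccc[nH]4)nc3I)c12 | target

Total step count: 9. Longest linear sequence: 9 steps, from 1 to 20. Compounds 4, 12 and 15 enter as purchased reagents.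

Steps most likely to fail

1. Step 6. The sulfonamide may attack the alkene terminus with allylic transposition, because the transposed alkene gains conjugation with the oxazole. The weakly acidic sulfonamide may also protonate the phosphine–azodicarboxylate adduct too slowly. The fallback sets out from 14 and replaces substitution at an activated alcohol by a metal-catalysed, branched-selective allylic amination. Alcohol 14 is acylated with ClCO2Me and pyridine in CH2Cl2 at 0 °C to the methyl carbonate F1. Treatment with allylamine, [Ir(cod)Cl]2 (2 mol %) and P(OPh)3 (8 mol %) in EtOH at rt to 50 °C should give the branched secondary amine F2. Allyliridium intermediates direct amine nucleophiles to the substituted allyl terminus, and monovalent iridium bearing phosphite ligands is not expected to insert into C(sp2)–I or C(sp2)–Br bonds at these temperatures. Sulfonylation with TsCl, Et3N and catalytic DMAP in CH2Cl2 brings the route back at 16.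

2. Step 5. Anionic polymerisation of acrolein or conjugate addition may compete with carbonyl addition of the fairly unreactive oxazolylmagnesium species. The fallback sets out from 11 and avoids acrolein, building the carbinol from a one-carbon electrophile and a vinyl nucleophile. Magnesium reagent 13, made as in the main route, is quenched with DMF at −40 °C to rt to give the oxazole-2-carbaldehyde F3. This aldehyde is then treated with CH2=CHMgBr in THF at −78 °C. Vinyl Grignard reagents undergo iodine–magnesium exchange only sluggishly, so addition to this very electrophilic aldehyde should prevail. The route is rejoined at 14.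

3. Step 4. Iodine may be taken up at C2 as well as at C4, or a second iodination may occur after proton shuffling between lithiated species, which would erode the selectivity for monoiodination. The fallback sets out from 8 and makes exhaustive iodination the goal. LiN(SiMe3)2 (2.5 equiv) and then I2 (2.5 equiv) in THF at −78 °C should give the 2,4-diiodooxazole F4. i-PrMgCl·LiCl (1.05 equiv) in THF at −78 °C should exchange only the C2 iodine, because that exchange gives the better stabilised carbanion flanked by O1 and N3, as is known for 2,4-dihalogenated 1,3-azoles. This produces magnesium reagent 13 without any amide base. Addition of acrolein 12 then brings the route back at 14.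

Further compounds
F1 | step 6 | 1-{5-[6-bromo-4-methoxy-1-(triisopropylsilyl)-1H-indol-3-yl]-4-iodooxazol-2-yl}allyl methyl carbonate (racemic) | COc1cc(Br)cc2n([Si](C(C)C)(C(C)C)C(C)C)cc(-c3oc(C(C=C)OC(=O)OC)nc3I)c12
F2 | step 6 | N-allyl-1-{5-[6-bromo-4-methoxy-1-(triisopropylsilyl)-1H-indol-3-yl]-4-iodooxazol-2-yl}prop-2-en-1-amine (racemic) | COc1cc(Br)cc2n([Si](C(C)C)(C(C)C)C(C)C)cc(-c3oc(C(C=C)NCC=C)nc3I)c12
F3 | step 5 | 5-[6-bromo-4-methoxy-1-(triisopropylsilyl)-1H-indol-3-yl]-4-iodooxazole-2-carbaldehyde | COc1cc(Br)cc2n([Si](C(C)C)(C(C)C)C(C)C)cc(-c3oc(C=O)nc3I)c12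
F4 | step 4 | 5-[6-bromo-4-methoxy-1-(triisopropylsilyl)-1H-indol-3-yl]-2,4-diiodooxazole | COc1cc(Br)cc2n([Si](C(C)C)(C(C)C)C(C)C)cc(-c3oc(I)nc3I)c12
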